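## Retrosynthetic overview

1. Lespecyrtin E4 (28) ⇒ bis-ether 24. One thermal operation runs two aryl-ether [3,3] shifts: the O3 1,1-dimethylpropargyl ether builds ring F (new C2–CH= and O3–CMe2 bonds), and the O9 1,1-dimethylallyl ether places the prenyl group on C10 and frees 9-OH.
2. Enabling feature: two ortho oxygen/carbon pairs, O3/C2 on ring A (ring F is O3–CMe2–CH=CH–C2) and O9/C10 on ring D (phenol next to prenyl), are both Claisen retrons. C8, the other neighbour of C9, is blocked by the ring E oxygen; C2 is the neighbour of C3 that lies para to O5, and ring B is at the saturated chroman level.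
3. 24 ⇒ pterocarpan 19 (O9 allylation, desilylation, O3 propargylation). 19 ⇒ isoflavone 15 by asymmetric transfer hydrogenation with dynamic kinetic resolution and acid-induced closure of ring C, which sets 6aR and 11aR.
4. 15 ⇒ Negishi coupling of iodochromone 12 (rings A and B, from 2,4-dihydroxyacetophenone) with bromochromene 8 (rings D and E, from 5-bromo-2,4-dihydroxybenzaldehyde by Dakin oxidation, O-propargylation and Claisen cyclisation).
5. Order of ring closure: E (fragment 8) and B (fragment 12), then C (step 8), then F last (step 13).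

Key step: step 13

Remark on numbering: pterocarpan numbering is used. Ring A = benzene C1–C4/C4a/C11b; ring B = O5–C6–C6a–C11a pyran; ring C = C6a–C6b–C10a–O11–C11a furan; ring D = benzene C6b–C10a; ring E = dimethylpyran on C7–C8 (O on C8); ring F = dimethylpyran on C2–C3 (O on C3). The target is (6aR,11aR), cis-fused.

Assumption: the transfer-hydrogenation catalyst is taken to follow its usual sense of induction for aryl ketones (the R,R-ligand gives the 4R benzylic alcohol); if the sense were opposite, the S,S-catalyst would be used.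

## Route

Step 1
Reactants: 1 5-bromo-2,4-dihydroxybenzaldehyde
Product: 2 5-bromo-2,4-bis(methoxymethoxy)benzaldehyde
Conditions: MOMCl, i-Pr2NEt, CH2Cl2, 0 °C → reflux
Reagents that add atoms: chloromethyl methyl ether, COCCl
Why: Williamson-type acetal etherification of both phenols (the chelated 2-OH needs excess reagent and warming); MOM is chosen because both groups are removed later by the acid that closes ring C.

Step 2
Reactants: 2 5-bromo-2,4-bis(methoxymethoxy)benzaldehyde
Product: 4 5-bromo-2,4-bis(methoxymethoxy)phenol, via aryl formate 3 (not isolated)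
Conditions: mCPBA, NaHCO3, CH2Cl2, 0 °C → rt; then K2CO3, MeOH, rt
Reagents that add atoms: 3-chloroperoxybenzoic acid, O=C(OO)c1cccc(Cl)c1
Why: Baeyer–Villiger (Dakin-type) oxidation, in which the electron-rich aryl group migrates in the Criegee adduct to give formate 3 and methanolysis then frees the phenol oxygen that becomes O8.

Step 3
Reactants: 4 5-bromo-2,4-bis(methoxymethoxy)phenol
Product: 5 1-bromo-2,4-bis(methoxymethoxy)-5-(2-methylbut-3-yn-2-yloxy)benzene
Conditions: 3-chloro-3-methylbut-1-yne, DBU, CuCl2·2H2O (cat.), MeCN, 0 °C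
Reagents that add atoms: 3-chloro-3-methylbut-1-yne, CC(C)(Cl)C#C
Why: copper-catalysed propargylic etherification of the phenoxide with the tertiary propargylic chloride (through a copper acetylide), the standard access to aryl 1,1-dimethylpropargyl ethers.

Step 4
Reactants: 5 1-bromo-2,4-bis(methoxymethoxy)-5-(2-methylbut-3-yn-2-yloxy)benzene
Product: 8 5-bromo-6,8-bis(methoxymethoxy)-2,2-dimethyl-2H-chromene, via allenylphenol 6 (not isolated), via ortho-quinone methide 7 (not isolated)
Conditions: PhNEt2, 170 °C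
Reagents that add atoms: none
Why: aromatic propargyl Claisen rearrangement to the only free ortho carbon (the other carries OMOM), enolisation to 6, 1,5-hydrogen shift to 7 and oxa-6π electrocyclisation close ring E with unambiguous regiochemistry.

Step 5
Reactants: 9 1-(2,4-dihydroxyphenyl)ethanone
Product: 10 1-[2-hydroxy-4-(triisopropylsilyloxy)phenyl]ethanone
Conditions: TIPSCl, imidazole, DMF, 0 °C → rt
Reagents that add atoms: chlorotri(propan-2-yl)silane, CC(C)[Si](Cl)(C(C)C)C(C)C
Why: selective silylation of the more acidic, non-chelated 4-OH, because the 2-OH is hydrogen-bonded to the ketone and stays free for the chromone synthesis.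

Step 6
Reactants: 10 1-[2-hydroxy-4-(triisopropylsilyloxy)phenyl]ethanone
Product: 12 3-iodo-7-(triisopropylsilyloxy)-4H-chromen-4-one, via enaminone 11 (not isolated)
Conditions: Me2NCH(OMe)2, toluene, 90 °C; then I2, CHCl3, rt
Reagents that add atoms: N,N-dimethylformamide dimethyl acetal, COC(OC)N(C)C; iodine, II
Why: enaminone condensation followed by iodine-induced cyclisation (α-iodination, attack of the phenol on the iminium carbon, loss of dimethylamine) is the standard synthesis of 3-iodochromones and closes ring B.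

Step 7
Reactants: 8 5-bromo-6,8-bis(methoxymethoxy)-2,2-dimethyl-2H-chromene; 12 3-iodo-7-(triisopropylsilyloxy)-4H-chromen-4-one
Product: 15 3-[6,8-bis(methoxymethoxy)-2,2-dimethyl-2H-chromen-5-yl]-7-(triisopropylsilyloxy)-4H-chromen-4-one, via aryllithium 13 (not isolated), via arylzinc chloride 14 (not isolated)
Conditions: n-BuLi, THF, −78 °C; ZnCl2, −78 °C → rt; then 12, Pd2(dba)3 (cat.), SPhos, THF, 50 °C
Reagents that add atoms: none
Why: bromine–lithium exchange, transmetalation to zinc and Negishi cross-coupling, in which SPhos supports di-ortho-substituted arylzincs and the anhydrous, base-free medium spares the silyl ether and the base-sensitive iodochromone.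

Step 8
Reactants: 15 3-[6,8-bis(methoxymethoxy)-2,2-dimethyl-2H-chromen-5-yl]-7-(triisopropylsilyloxy)-4H-chromen-4-one
Product: 19 (6aR,11aR)-3-(triisopropylsilyloxy)-7,8-(2,2-dimethylpyrano)pterocarpan-9-ol, via isoflavanone 16 (not isolated), via cis-isoflavan-4-ol 17 (not isolated), via dihydroxy isoflavan-4-ol 18 (not isolated)
Conditions: RuCl[(R,R)-TsDPEN](p-cymene) (cat.), HCO2H/Et3N (5:2), EtOAc, 40 °C; then HCl, MeOH, 45 °C
Reagents that add atoms: none
Why: Noyori-type asymmetric transfer hydrogenation, in which conjugate reduction gives isoflavanone 16 whose C3 epimerises under the amine conditions, so that ketone reduction proceeds with dynamic kinetic resolution (hydride anti to the 3-aryl group, catalyst-controlled 4R) to cis-(3R,4R)-alcohol 17; acid then removes both MOM groups and the C4 benzylic cation is trapped by the 2'-OH in an SN1 closure that can only give the cis-fused ring C, so C3 (R) becomes C6a (R) and dictates C11a (R).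

Step 9
Reactants: 20 2-methylbut-3-en-2-ol
Product: 21 tert-butyl 2-methylbut-3-en-2-yl carbonate
Conditions: n-BuLi, THF, −78 °C; then Boc2O, −78 → 0 °C
Reagents that add atoms: di-tert-butyl dicarbonate, CC(C)(C)OC(=O)OC(=O)OC(C)(C)C
Why: acylation of the lithium alkoxide with Boc2O gives the tertiary allylic carbonate that serves as the π-allyl precursor.

Step 10
Reactants: 19 (6aR,11aR)-3-(triisopropylsilyloxy)-7,8-(2,2-dimethylpyrano)pterocarpan-9-ol; 21 tert-butyl 2-methylbut-3-en-2-yl carbonate
Product: 22 (6aR,11aR)-9-(2-methylbut-3-en-2-yloxy)-3-(triisopropylsilyloxy)-7,8-(2,2-dimethylpyrano)pterocarpan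
Conditions: Pd(PPh3)4 (cat.), THF, 0 °C
Reagents that add atoms: none
Why: Tsuji–Trost O-allylation, in which zerovalent palladium ionises 21 to a 1,1-dimethyl-π-allyl complex with loss of CO2, the tert-butoxide deprotonates the only free phenol (9-OH), and the phenoxide attacks the more substituted terminus at low temperature to give the tertiary (reverse-prenyl) ether.

Step 11
Reactants: 22 (6aR,11aR)-9-(2-methylbut-3-en-2-yloxy)-3-(triisopropylsilyloxy)-7,8-(2,2-dimethylpyrano)pterocarpan
Product: 23 (6aR,11aR)-9-(2-methylbut-3-en-2-yloxy)-7,8-(2,2-dimethylpyrano)pterocarpan-3-ol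
Conditions: TBAF, AcOH, THF, 0 °C
Reagents that add atoms: none
Why: fluoride cleaves the aryl silyl ether at 0 °C under buffered conditions without touching the acid- and heat-sensitive tertiary allyl ether.

Step 12
Reactants: 23 (6aR,11aR)-9-(2-methylbut-3-en-2-yloxy)-7,8-(2,2-dimethylpyrano)pterocarpan-3-ol
Product: 24 (6aR,11aR)-9-(2-methylbut-3-en-2-yloxy)-3-(2-methylbut-3-yn-2-yloxy)-7,8-(2,2-dimethylpyrano)pterocarpan
Conditions: 3-chloro-3-methylbut-1-yne, DBU, CuCl2·2H2O (cat.), MeCN, 0 °C
Reagents that add atoms: 3-chloro-3-methylbut-1-yne, CC(C)(Cl)C#C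
Why: the same copper-catalysed propargylic etherification as in step 3, run at 0 °C so that the O9 allyl ether does not yet rearrange.

Step 13
Reactants: 24 (6aR,11aR)-9-(2-methylbut-3-en-2-yloxy)-3-(2-methylbut-3-yn-2-yloxy)-7,8-(2,2-dimethylpyrano)pterocarpan
Product: 28 Lespecyrtin E4, via prenyl phenol 25 (not isolated), via allenylphenol 26 (not isolated), via ortho-quinone methide 27 (not isolated)
Conditions: PhNEt2, 110 °C, then 175 °C, degassed, sealed tube
Reagents that add atoms: none
Why: At 110 °C the O9 1,1-dimethylallyl ether undergoes an aromatic Claisen [3,3] shift to C10 and re-aromatises to phenol 25; at 175 °C the O3 1,1-dimethylpropargyl ether undergoes the propargyl Claisen [3,3] shift to C2, enolises to allenylphenol 26, a 1,5-hydrogen shift gives ortho-quinone methide 27 and a thermal disrotatory oxa-6π electrocyclisation (O3 onto the CMe2 terminus) closes ring F. The closest known reactions are the thermal conversion of aryl 1,1-dimethylpropargyl ethers into 2,2-dimethyl-2H-chromenes and the Claisen rearrangement of aryl 1,1-dimethylallyl ethers to ortho-prenylphenols, here run in one flask. No stereocentre is created, and C6a and C11a are not at risk because the medium is neutral to basic and aprotic (the aniline solvent also suppresses acid-induced opening of ring C, chroman formation from the new ortho-prenylphenol and hydration of the chromenes). At ring D the shift must go to C10, which is secured because C8, the only other ortho carbon of O9, carries the ring E oxygen, so a shift there cannot re-aromatise and reverts. At ring A the shift must go to C2 rather than C4: C2 lies para to the donor O5 (the position favoured in [3,3] shifts of meta-donor aryl ethers) and is flanked only by C1–H, whereas C4 is wedged between O3 and O5, and because ring B is at the chroman level there is no carbonyl conjugated to ring A whose bond fixation would steer the shift to C4 as it does in 7-propargyloxy chromones and coumarins. The allyl ether rearranges at the lower temperature, so ring D is fully substituted before ring F closes and ring F is the last ring formed.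

## Compound list

1 | 5-bromo-2,4-dihydroxybenzaldehyde | O=Cc1cc(Br)c(O)cc1O | starting material
2 | 5-bromo-2,4-bis(methoxymethoxy)benzaldehyde | O=Cc1cc(Br)c(OCOC)cc1OCOC | intermediate
3 | 5-bromo-2,4-bis(methoxymethoxy)phenyl formate | O=COc1cc(Br)c(OCOC)cc1OCOC | intermediate
4 | 5-bromo-2,4-bis(methoxymethoxy)phenol | Oc1cc(Br)c(OCOC)cc1OCOC | intermediate
5 | 1-bromo-2,4-bis(methoxymethoxy)-5-(2-methylbut-3-yn-2-yloxy)benzene | C#CC(C)(C)Oc1cc(Br)c(OCOC)cc1OCOC | intermediate
6 | 3-bromo-4,6-bis(methoxymethoxy)-2-(3-methylbuta-1,2-dienyl)phenol | CC(C)=C=Cc1c(O)c(OCOC)cc(OCOC)c1Br | intermediate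
7 | 5-bromo-2,4-bis(methoxymethoxy)-6-(3-methylbut-2-enylidene)cyclohexa-2,4-dienone | CC(C)=CC=C1C(=O)C(OCOC)=CC(OCOC)=C1Br | intermediate
8 | 5-bromo-6,8-bis(methoxymethoxy)-2,2-dimethyl-2H-chromene | CC1(C)C=Cc2c(Br)c(OCOC)cc(OCOC)c2O1 | intermediate
9 | 1-(2,4-dihydroxyphenyl)ethanone | CC(=O)c1ccc(O)cc1O | starting material
10 | 1-[2-hydroxy-4-(triisopropylsilyloxy)phenyl]ethanone | CC(=O)c1ccc(O[Si](C(C)C)(C(C)C)C(C)C)cc1O | intermediate
11 | (E)-3-(dimethylamino)-1-[2-hydroxy-4-(triisopropylsilyloxy)phenyl]prop-2-en-1-one | CN(C)/C=C/C(=O)c1ccc(O[Si](C(C)C)(C(C)C)C(C)C)cc1O | intermediate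
12 | 3-iodo-7-(triisopropylsilyloxy)-4H-chromen-4-one | O=c1c(I)coc2cc(O[Si](C(C)C)(C(C)C)C(C)C)ccc12 | intermediate
13 | [6,8-bis(methoxymethoxy)-2,2-dimethyl-2H-chromen-5-yl]lithium | [Li]c1c(OCOC)cc(OCOC)c2OC(C)(C)C=Cc12 | intermediate
14 | [6,8-bis(methoxymethoxy)-2,2-dimethyl-2H-chromen-5-yl]zinc chloride | Cl[Zn]c1c(OCOC)cc(OCOC)c2OC(C)(C)C=Cc12 | intermediate
15 | 3-[6,8-bis(methoxymethoxy)-2,2-dimethyl-2H-chromen-5-yl]-7-(triisopropylsilyloxy)-4H-chromen-4-one (isoflavone) | O=c1c(-c2c(OCOC)cc(OCOC)c3OC(C)(C)C=Cc23)coc2cc(O[Si](C(C)C)(C(C)C)C(C)C)ccc12 | intermediate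
16 | 3-[6,8-bis(methoxymethoxy)-2,2-dimethyl-2H-chromen-5-yl]-7-(triisopropylsilyloxy)chroman-4-one (isoflavanone, C3 epimerising, drawn without configuration) | O=C1c2ccc(O[Si](C(C)C)(C(C)C)C(C)C)cc2OCC1c1c(OCOC)cc(OCOC)c2OC(C)(C)C=Cc12 | intermediate
17 | (3R,4R)-3-[6,8-bis(methoxymethoxy)-2,2-dimethyl-2H-chromen-5-yl]-7-(triisopropylsilyloxy)chroman-4-ol (cis) | O[C@H]1c2ccc(O[Si](C(C)C)(C(C)C)C(C)C)cc2OC[C@H]1c1c(OCOC)cc(OCOC)c2OC(C)(C)C=Cc12 | intermediate
18 | (3R,4R)-3-(6,8-dihydroxy-2,2-dimethyl-2H-chromen-5-yl)-7-(triisopropylsilyloxy)chroman-4-ol | O[C@H]1c2ccc(O[Si](C(C)C)(C(C)C)C(C)C)cc2OC[C@H]1c1c(O)cc(O)c2OC(C)(C)C=Cc12 | intermediate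
19 | (6aR,11aR)-3-(triisopropylsilyloxy)-7,8-(2,2-dimethylpyrano)pterocarpan-9-ol (pyran O on C8, CH=CH on C7; C10–H and C2–H free) | c1c(O)c2c(c3c1O[C@H]1c4ccc(O[Si](C(C)C)(C(C)C)C(C)C)cc4OC[C@@H]31)C=CC(C)(C)O2 | intermediate
20 | 2-methylbut-3-en-2-ol | CC(C)(O)C=C | starting material
21 | tert-butyl 2-methylbut-3-en-2-yl carbonate | CC(C)(C=C)OC(=O)OC(C)(C)C | intermediate
22 | (6aR,11aR)-9-(2-methylbut-3-en-2-yloxy)-3-(triisopropylsilyloxy)-7,8-(2,2-dimethylpyrano)pterocarpan | c1c(OC(C)(C)C=C)c2c(c3c1O[C@H]1c4ccc(O[Si](C(C)C)(C(C)C)C(C)C)cc4OC[C@@H]31)C=CC(C)(C)O2 | intermediate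
23 | (6aR,11aR)-9-(2-methylbut-3-en-2-yloxy)-7,8-(2,2-dimethylpyrano)pterocarpan-3-ol | c1c(OC(C)(C)C=C)c2c(c3c1O[C@H]1c4ccc(O)cc4OC[C@@H]31)C=CC(C)(C)O2 | intermediate
24 | (6aR,11aR)-9-(2-methylbut-3-en-2-yloxy)-3-(2-methylbut-3-yn-2-yloxy)-7,8-(2,2-dimethylpyrano)pterocarpan | c1c(OC(C)(C)C=C)c2c(c3c1O[C@H]1c4ccc(OC(C)(C)C#C)cc4OC[C@@H]31)C=CC(C)(C)O2 | intermediate
25 | (6aR,11aR)-10-(3-methylbut-2-enyl)-3-(2-methylbut-3-yn-2-yloxy)-7,8-(2,2-dimethylpyrano)pterocarpan-9-ol | CC(C)=CCc1c(O)c2c(c3c1O[C@H]1c4ccc(OC(C)(C)C#C)cc4OC[C@@H]31)C=CC(C)(C)O2 | intermediate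
26 | (6aR,11aR)-2-(3-methylbuta-1,2-dienyl)-10-(3-methylbut-2-enyl)-7,8-(2,2-dimethylpyrano)pterocarpan-3,9-diol | CC(C)=CCc1c(O)c2c(c3c1O[C@H]1c4cc(C=C=C(C)C)c(O)cc4OC[C@@H]31)C=CC(C)(C)O2 | intermediate
27 | ring A ortho-quinone methide of 26 (C3 ketone, exocyclic C2=CH–CH=CMe2; 6aR,11aR) | CC(C)=CCc1c(O)c2c(c3c1O[C@H]1C4=CC(=CC=C(C)C)C(=O)C=C4OC[C@@H]31)C=CC(C)(C)O2 | intermediate
28 | Lespecyrtin E4, (6aR,11aR) | CC(C)=CCc1c(O)c2c(c3c1O[C@H]1c4cc5c(cc4OC[C@@H]31)OC(C)(C)C=C5)C=CC(C)(C)O2 | target

## Step count and risks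

Total step count: 13. Longest linear sequence: 10 (steps 1–4, 7, 8, 10–13).

Steps most likely to fail:

1. Step 13. What may go wrong: poor site discrimination in the ring A sigmatropic shift (delivery to C4 instead of C2), or fragmentation of the O9 tertiary allyl ether with loss of isoprene before it rearranges. Fallback, setting out from 23 and coming back at 28: 23 is heated in toluene at 110 °C so that only the allyl ether rearranges, giving (6aR,11aR)-10-(3-methylbut-2-enyl)-7,8-(2,2-dimethylpyrano)pterocarpan-3,9-diol F1. Ring D is then fully substituted, so iodination with N-iodosuccinimide (CH2Cl2, −20 °C) can only occur on ring A and, as an electrophilic substitution, should go ortho to 3-OH and para to O5 to give the 2-iodo-3,9-diol F2. Heck coupling of F2 with 20 (Pd(OAc)2, P(o-tol)3, Et3N, MeCN, 80 °C) should give the (E)-2-(3-hydroxy-3-methylbut-1-enyl)-3,9-diol F3. PPTS in toluene at 60 °C then ionises the tertiary allylic alcohol to the ortho-quinone-methide-type cation, which closes ring F by C–O bond formation to give 28.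

2. Step 7. What may go wrong: slow transmetalation and reductive elimination at the di-ortho-substituted aryl group, so that protodemetalation and homocoupling take over. Fallback, setting out from 8 and coming back at 16: commercial 7-hydroxychroman-4-one F4 is silylated (TIPSCl, imidazole, DMF) to 7-(triisopropylsilyloxy)chroman-4-one F5. Ketone α-arylation of F5 with bromide 8 (Pd2(dba)3, XPhos, NaOt-Bu, toluene, 80 °C) should give isoflavanone 16 directly, which then enters the transfer hydrogenation and acid treatment of step 8 with the conjugate-reduction stage skipped.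

3. Step 8. What may go wrong: incomplete dynamic kinetic resolution because the bulky 3-aryl group slows the ketone reduction (erosion of enantiopurity), or loss of the silyl ether and acid damage to the chromene during the acidic stage. Fallback, setting out from 15 and coming back at 19: 15 is reduced with NaBH4 (THF/EtOH, 0 °C → rt) to the racemic isoflavan-4-ol F6 (cis/trans mixture). HCl in MeOH removes the MOM groups and closes ring C to the racemic cis-pterocarpan F7. Preparative chromatography on a chiral polysaccharide phase (supercritical CO2/MeOH) then delivers the (6aR,11aR)-enantiomer 19, so resolution replaces asymmetric catalysis.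

Further compounds
F1 | step 13 | (6aR,11aR)-10-(3-methylbut-2-enyl)-7,8-(2,2-dimethylpyrano)pterocarpan-3,9-diol | CC(C)=CCc1c(O)c2c(c3c1O[C@H]1c4ccc(O)cc4OC[C@@H]31)C=CC(C)(C)O2
F2 | step 13 | (6aR,11aR)-2-iodo-10-(3-methylbut-2-enyl)-7,8-(2,2-dimethylpyrano)pterocarpan-3,9-diol | CC(C)=CCc1c(O)c2c(c3c1O[C@H]1c4cc(I)c(O)cc4OC[C@@H]31)C=CC(C)(C)O2
F3 | step 13 | (6aR,11aR)-2-[(E)-3-hydroxy-3-methylbut-1-enyl]-10-(3-methylbut-2-enyl)-7,8-(2,2-dimethylpyrano)pterocarpan-3,9-diol | CC(C)=CCc1c(O)c2c(c3c1O[C@H]1c4cc(/C=C/C(C)(C)O)c(O)cc4OC[C@@H]31)C=CC(C)(C)O2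
F4 | step 7 | 7-hydroxychroman-4-one | O=C1CCOc2cc(O)ccc12
F5 | step 7 | 7-(triisopropylsilyloxy)chroman-4-one | O=C1CCOc2cc(O[Si](C(C)C)(C(C)C)C(C)C)ccc12
F6 | step 8 | racemic 3-[6,8-bis(methoxymethoxy)-2,2-dimethyl-2H-chromen-5-yl]-7-(triisopropylsilyloxy)chroman-4-ol (cis/trans mixture) | OC1c2ccc(O[Si](C(C)C)(C(C)C)C(C)C)cc2OCC1c1c(OCOC)cc(OCOC)c2OC(C)(C)C=Cc12
F7 | step 8 | racemic cis-3-(triisopropylsilyloxy)-7,8-(2,2-dimethylpyrano)pterocarpan-9-ol | c1c(O)c2c(c3c1OC1c4ccc(O[Si](C(C)C)(C(C)C)C(C)C)cc4OCC31)C=CC(C)(C)O2
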